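**Retrosynthetic overview**
1. Hispidulin 7-sulfate ⇒ the aryl C6–OCH3 carbon–oxygen bond, made last by copper-catalysed coupling of methoxide with 6-iodoapigenin 7-sulfate (key step, new).
2. 6-Iodoapigenin 7-sulfate ⇒ C6–H iodination of apigenin 7-sulfate. The free 5-OH and the blocked 7-oxygen steer iodine to C6.
3. Apigenin 7-sulfate ⇒ the O7–S bond, by regioselective sulfation of apigenin, a cheap bulk flavone.
4. Rings: none is built. Rings A, C and B come intact with apigenin, so all steps are spent on the ring A substituents.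

Assumption: the target has no stereocentre and is achiral, so there is no enantiomer to select; it is delivered as the free hydrogen sulfate drawn in the SMILES, with potassium salt 5 as the storage form.

**Route**

Step 1
Reactants: 1 apigenin (5,7,4'-trihydroxyflavone)
Product: 3 potassium apigenin 7-sulfate, via tetrabutylammonium apigenin 7-sulfate 2 (not isolated)
Conditions: Bu4NHSO4 (1.1 equiv), DCC (3 equiv), pyridine, 4 °C, 48 h; filter; then KOAc, MeOH, rt, collect the precipitate
Reagents that add atoms: tetrabutylammonium hydrogen sulfate, CCCC[N+](CCCC)(CCCC)CCCC.OS(=O)(=O)[O-]; KOAc (potassium acetate), CC(=O)[O-].[K+]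
Why: Carbodiimide-mediated O-sulfation, in which DCC activates hydrogen sulfate as an O-sulfonatoisourea, takes the most acidic and unhindered 7-OH first at 4 °C while the 4'-OH reacts more slowly and the 5-OH stays locked in its hydrogen bond to the C4 carbonyl, and cation metathesis with KOAc then precipitates salt 3, with no stereocentre involved.

Step 2
Reactants: 3 potassium apigenin 7-sulfate
Product: 4 potassium 6-iodoapigenin 7-sulfate
Conditions: NIS (1.05 equiv), DMF, rt, dark, 12 h; precipitate with Et2O, C18 filtration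
Reagents that add atoms: N-iodosuccinimide, O=C1CCC(=O)N1I
Why: Electrophilic aromatic iodination under neutral conditions attacks the carbon ortho to the 5-OH (C6) rather than C8 in flavones that have a free chelated 5-OH and a substituted 7-oxygen, ring B is less activated because it has a single OH and is conjugated to the electron-poor pyranone, and the sulfate monoester, the enone and the phenols are inert to NIS.

Step 3
Reactants: 4 potassium 6-iodoapigenin 7-sulfate
Product: 6 hispidulin 7-sulfate, via potassium hispidulin 7-sulfate 5 (not isolated)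
Conditions: CuI (20 mol %), 3,4,7,8-tetramethyl-1,10-phenanthroline (40 mol %), NaOMe (4 equiv), MeOH–DMF 1:2, 75 °C, under argon, 16 h; then 0.5 M HCl, 0 °C, pH 2; C18 desalting, freeze-drying
Reagents that add atoms: NaOMe (sodium methoxide), C[O-].[Na+]
Why: Proposed new method: an Ullmann-type copper-catalysed C–O coupling run for the first time on an aryl iodide that carries a free aryl sulfate monoester, in which the anionic 7-OSO3 group ortho to the C6–I bond is meant to serve as a built-in ligand (six-membered Cu–O–S–O–C7–C6 chelate) that draws the phenanthroline-bound monovalent copper methoxide to the doubly ortho-substituted carbon, oxidative addition gives a trivalent aryl copper methoxide that reductively eliminates the C6–OMe bond, the sulfate monoanion resists methoxide and the 4'- and 5-phenoxides make C2 of the pyranone too electron-rich for ring opening, the closest known reaction types being the ortho-carboxylate-accelerated Ullmann couplings of 2-halobenzoic acids (Hurtley type) and the CuBr/NaOMe methoxylation of unprotected bromohydroxyflavones, and cold HCl finally protonates salt 5 to the free hydrogen sulfate 6.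

**Compound list**
1 | apigenin, 5,7-dihydroxy-2-(4-hydroxyphenyl)-4H-chromen-4-one | O=c1cc(-c2ccc(O)cc2)oc2cc(O)cc(O)c12 | starting material
2 | tetrabutylammonium apigenin 7-sulfate | CCCC[N+](CCCC)(CCCC)CCCC.O=c1cc(-c2ccc(O)cc2)oc2cc(OS(=O)(=O)[O-])cc(O)c12 | intermediate
3 | potassium apigenin 7-sulfate | [K+].O=c1cc(-c2ccc(O)cc2)oc2cc(OS(=O)(=O)[O-])cc(O)c12 | intermediate
4 | potassium 6-iodoapigenin 7-sulfate (iodine at C6, between the 5-OH and the 7-sulfate) | [K+].[O-]S(=O)(=O)Oc1cc2oc(-c3ccc(O)cc3)cc(=O)c2c(O)c1I | intermediate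
5 | potassium hispidulin 7-sulfate (phenols drawn protonated) | [K+].COc1c(OS(=O)(=O)[O-])cc2oc(-c3ccc(O)cc3)cc(=O)c2c1O | intermediate
6 | hispidulin 7-sulfate, 5-hydroxy-2-(4-hydroxyphenyl)-6-methoxy-4-oxo-4H-chromen-7-yl hydrogen sulfate (achiral) | COc1c(OS(=O)(=O)O)cc2oc(-c3ccc(O)cc3)cc(=O)c2c1O | target

**Step count**
Total steps: 3. Longest linear sequence: 3 (1 → 3 → 4 → 6).

**Three steps most likely to fail**

Step 3, the new C–O coupling, carries the highest risk.
- It may fail by hydrodeiodination back to 3, by copper being tied up at the 5-oxido-4-keto site, or by sluggish reaction at the hindered carbon.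
- The fallback uses only known chemistry. It sets out from 1 and comes back at 5.
- In it the coupling is run on a protected flavone and the sulfate is put on last.
- BnBr and K2CO3 in DMF give 7,4'-di-O-benzylapigenin F1, with the chelated 5-OH left free.
- BnNMe3ICl2 and CaCO3 in CH2Cl2–MeOH give 7,4'-di-O-benzyl-6-iodoapigenin F2.
- CuBr and NaOMe in DMF–MeOH at 110 °C give 7,4'-di-O-benzylhispidulin F3.
- H2 over Pd/C gives hispidulin F4.
- Bu4NHSO4 and DCC in pyridine at 4 °C give tetrabutylammonium hispidulin 7-sulfate F5.
- KOAc in MeOH converts F5 into 5, which is acidified to 6 as in step 3.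

Step 2 carries a site-selectivity risk.
- Iodine may go to C8 or to C3' of the free ring B phenol, or add twice.
- The site is checked by HMBC from the chelated 5-OH proton to the iodine-bearing carbon.
- The fallback sets out from 1 and comes back at 4.
- It iodinates before sulfation, on a substrate whose 7-OH and ring B phenol are masked.
- MOMCl and iPr2NEt give 7,4'-bis-O-(methoxymethyl)apigenin F6.
- NIS in DMF gives 6-iodo-7,4'-bis-O-(methoxymethyl)apigenin F7, which belongs to the substrate class for which neutral iodination is C6-selective.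
- HCl in MeOH gives 6-iodoapigenin F8.
- SO3·NMe3 with K2CO3 (1 equiv) in DMF sulfates the 7-OH of F8, made more acidic by the ortho iodine, and gives 4 directly.

Step 1 carries a risk of 7- versus 4'-selectivity and of over-sulfation to the 7,4'-disulfate.
- The fallback sets out from 1 and comes back at 3.
- It replaces kinetic selection among free phenols by protecting-group control.
- Ac2O in pyridine gives 5,7,4'-tri-O-acetylapigenin F9.
- PhSH and imidazole in NMP remove only the 7-acetate and give 5,4'-di-O-acetylapigenin F10.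
- SO3·pyridine in DMF gives pyridinium 5,4'-di-O-acetylapigenin 7-sulfate F11.
- K2CO3 in MeOH removes both acetates, exchanges the cation and gives 3.

**Further compounds**
F1 | step 3 | 7,4'-di-O-benzylapigenin | O=c1cc(-c2ccc(OCc3ccccc3)cc2)oc2cc(OCc3ccccc3)cc(O)c12
F2 | step 3 | 7,4'-di-O-benzyl-6-iodoapigenin | Ic1c(O)c2c(=O)cc(-c3ccc(OCc4ccccc4)cc3)oc2cc1OCc1ccccc1
F3 | step 3 | 7,4'-di-O-benzylhispidulin | COc1c(OCc2ccccc2)cc2oc(-c3ccc(OCc4ccccc4)cc3)cc(=O)c2c1O
F4 | step 3 | hispidulin | COc1c(O)cc2oc(-c3ccc(O)cc3)cc(=O)c2c1O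
F5 | step 3 | tetrabutylammonium hispidulin 7-sulfate | CCCC[N+](CCCC)(CCCC)CCCC.COc1c(OS(=O)(=O)[O-])cc2oc(-c3ccc(O)cc3)cc(=O)c2c1O
F6 | step 2 | 7,4'-bis-O-(methoxymethyl)apigenin | COCOc1ccc(cc1)-c1cc(=O)c2c(O)cc(OCOC)cc2o1
F7 | step 2 | 6-iodo-7,4'-bis-O-(methoxymethyl)apigenin | Ic1c(O)c2c(=O)cc(-c3ccc(OCOC)cc3)oc2cc1OCOC
F8 | step 2 | 6-iodoapigenin | Ic1c(O)c2c(=O)cc(-c3ccc(O)cc3)oc2cc1O
F9 | step 1 | 5,7,4'-tri-O-acetylapigenin | CC(=O)Oc1ccc(cc1)-c1cc(=O)c2c(OC(C)=O)cc(OC(C)=O)cc2o1
F10 | step 1 | 5,4'-di-O-acetylapigenin | CC(=O)Oc1ccc(cc1)-c1cc(=O)c2c(OC(C)=O)cc(O)cc2o1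
F11 | step 1 | pyridinium 5,4'-di-O-acetylapigenin 7-sulfate | c1cc[nH+]cc1.CC(=O)Oc1ccc(cc1)-c1cc(=O)c2c(OC(C)=O)cc(OS(=O)(=O)[O-])cc2o1
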